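**Strategy**

The flavanone is cut at O1–C8a and C4–C4a. The O1–C2–C3–C4 segment of the pyranone ring, which bridges the neighbouring A-ring carbons C8a and C4a, corresponds atom for atom to the ring of a 4-aryloxetan-2-one, and the oxygen on C5, next to C4a, biases an aryne spanning C4a–C8a so that a nucleophile enters at C8a. In one operation the aryne should insert into the acyl–oxygen bond of the lactone, which enlarges the oxetanone to the pyranone and carries the C2 configuration, set beforehand in the lactone, through unchanged. The aryne source is a hexasubstituted ortho-silylaryl triflate made from 2,4,6-trihydroxybenzaldehyde.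

Key step: step 8

**Remarks and assumptions**

- Atom labels (O1, C2 … C8a) follow flavanone numbering.
- Assumption: in step 7, O-trimethylsilylquinidine is taken as the pseudoenantiomer that sends the enolate to the Si face of the aldehyde, by analogy with its sense in ketene–aldehyde cycloadditions. If the first run gives the (R)-lactone, O-trimethylsilylquinine is used with nothing else changed.
- 4-Formylphenyl acetate (14) is a catalogue compound and is bought.
- The priorities at the carbinol carbon are the same in lactone 17 and in flavanones 19 and 20 (O > aryl > CH2 > H), so retention maps (S) onto (2S).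
- Protecting groups: MOM ethers on the A ring tolerate butyllithium, fluoride and 200 °C. The B-ring acetate is a far weaker donor than an ether and falls off in the same acidic methanolysis as the MOM ethers.

**Route**

Step 1
Reactants: 1 2,4,6-trihydroxybenzaldehyde
Product: 2 2-hydroxy-4,6-bis(methoxymethoxy)benzaldehyde
Conditions: MOMCl (2.2 equiv), iPr2NEt (2.5 equiv), CH2Cl2, 0 °C to rt
Reagents that add atoms: chloromethyl methyl ether, COCCl
Why: Williamson-type O-alkylation in which the hydroxyl that stays hydrogen-bonded to the formyl oxygen is the least nucleophilic, so two equivalents of the chloride should stop at the 4,6-bis-ether.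

Step 2
Reactants: 2 2-hydroxy-4,6-bis(methoxymethoxy)benzaldehyde; 3 prenyl bromide (1-bromo-3-methylbut-2-ene)
Product: 4 2,4-bis(methoxymethoxy)-6-[(3-methylbut-2-en-1-yl)oxy]benzaldehyde
Conditions: K2CO3, acetone, reflux
Reagents that add atoms: none
Why: Williamson ether synthesis in which the chelated phenoxide is alkylated on oxygen by the reactive allylic bromide (SN2), the carbonate base leaving aldehyde and MOM ethers untouched.

Step 3
Reactants: 4 2,4-bis(methoxymethoxy)-6-[(3-methylbut-2-en-1-yl)oxy]benzaldehyde
Product: 7 6-hydroxy-2,4-bis(methoxymethoxy)-3-(3-methylbut-2-en-1-yl)benzaldehyde, via ortho-dienone 5 (not isolated), via para-dienone 6 (not isolated)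
Conditions: PhNEt2, 200 °C, Ar
Reagents that add atoms: none
Why: aromatic Claisen rearrangement followed by Cope rearrangement (para-Claisen), in which the first [3,3] shift gives a crowded 1,1-dimethylallyl dienone and a second [3,3] shift passes the chain to the carbon para to oxygen, between the two MOM ethers, where it arrives as a normal prenyl group and the ring rearomatises by enolisation.

Step 4
Reactants: 7 6-hydroxy-2,4-bis(methoxymethoxy)-3-(3-methylbut-2-en-1-yl)benzaldehyde
Product: 9 3,5-bis(methoxymethoxy)-2-methyl-4-(3-methylbut-2-en-1-yl)phenol, via aryl ethyl carbonate 8 (not isolated)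
Conditions: ClCO2Et, Et3N, THF, 0 °C; then NaBH4, H2O/THF, 0 °C to rt
Reagents that add atoms: ethyl chloroformate, CCOC(=O)Cl (its atoms are held only in intermediate 8)
Why: reductive deoxygenation of an ortho-hydroxybenzaldehyde through its mixed carbonate, in which borohydride reduces the aldehyde, the carbonate shifts to the benzylic alkoxide and leaves to give an ortho-quinone methide, and a second hydride reduces this to the methyl group under conditions that spare MOM ethers and alkene.

Step 5
Reactants: 9 3,5-bis(methoxymethoxy)-2-methyl-4-(3-methylbut-2-en-1-yl)phenol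
Product: 10 2-bromo-3,5-bis(methoxymethoxy)-6-methyl-4-(3-methylbut-2-en-1-yl)phenol
Conditions: NBS (1.0 equiv), CH2Cl2, −78 °C
Reagents that add atoms: N-bromosuccinimide, O=C1CCC(=O)N1Br
Why: electrophilic aromatic bromination at the only unsubstituted ring carbon, which is ortho or para to all three oxygens and should react at low temperature faster than the trisubstituted alkene.

Step 6
Reactants: 10 2-bromo-3,5-bis(methoxymethoxy)-6-methyl-4-(3-methylbut-2-en-1-yl)phenol
Product: 13 3,5-bis(methoxymethoxy)-2-methyl-4-(3-methylbut-2-en-1-yl)-6-(trimethylsilyl)phenyl trifluoromethanesulfonate, via aryl trimethylsilyl ether 11 (not isolated), via lithium 2-silylphenoxide 12 (not isolated)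
Conditions: HMDS, THF, 65 °C, evaporate; n-BuLi, THF, −100 to −78 °C; Tf2O, −100 to −78 °C
Reagents that add atoms: hexamethyldisilazane, C[Si](C)(C)N[Si](C)(C)C; trifluoromethanesulfonic anhydride, O=S(=O)(OS(=O)(=O)C(F)(F)F)C(F)(F)F
Why: O-silylation, bromine–lithium exchange and anionic 1,3 O-to-C silyl shift (retro-Brook rearrangement) should give a lithium phenoxide that is triflated in the same flask, the exchange at −100 °C being faster than deprotonation at the benzylic-allylic CH2.

Step 7
Reactants: 14 4-formylphenyl acetate (4-acetoxybenzaldehyde); 15 acetyl chloride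
Product: 17 (S)-4-(4-acetoxyphenyl)oxetan-2-one, via ketene 16 (not isolated)
Conditions: O-TMS-quinidine (15 mol%), LiClO4, iPr2NEt, CH2Cl2/Et2O, −78 to −40 °C, AcCl added over 4 h
Reagents that add atoms: none
Why: catalytic asymmetric ketene–aldehyde [2+2] cycloaddition (acyl halide–aldehyde cyclocondensation), in which the alkaloid turns ketene into a chiral ammonium enolate that adds to the lithium-activated aldehyde on its Si face through a closed transition state, setting C4 as (S), and ring closure onto the acylammonium releases the catalyst.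

Step 8
Reactants: 13 3,5-bis(methoxymethoxy)-2-methyl-4-(3-methylbut-2-en-1-yl)-6-(trimethylsilyl)phenyl trifluoromethanesulfonate; 17 (S)-4-(4-acetoxyphenyl)oxetan-2-one
Product: 19 (2S)-2-(4-acetoxyphenyl)-5,7-bis(methoxymethoxy)-8-methyl-6-(3-methylbut-2-en-1-yl)chroman-4-one, via aryne 18 (not isolated)
Conditions: CsF (3 equiv), MeCN/toluene 1:1, 25 °C, 13 added over 6 h to 17 (2 equiv)
Reagents that add atoms: none
Why: Proposed new method: fluoride removes the silyl group and triflate departs to give aryne 18; an endocyclic lone pair of lactone 17 is expected to add at C8a, the resulting C4a carbanion then adds to the carbonyl carbon attached to the now positively charged oxygen, and the fused four-membered alkoxide opens by breaking the original acyl–oxygen bond, so that O1–C8a and C4–C4a are made in one pass. The nearest known reactions are aryne σ-insertions into the N–C(O) bond of β-lactams, which give dihydroquinolinones, and aryne annulations of salicylates to xanthones; a lactone oxygen is a weaker and so far untried donor, although oxygens of cyclic ethers are known to add to arynes. The pyranone ring arises by two-carbon enlargement of the oxetanone (four to six ring atoms) through this addition–fragmentation, not by closure of an open chain, and relief of β-lactone strain drives it. No stereocentre is formed: C2 is brought in by 17 and none of its bonds is broken, so the (S) configuration should be carried into 19 unchanged. Regioselectivity (oxygen at C8a, acyl at C4a) is expected from the C5 MOM ether, whose inductive pull distorts the aryne so that the nucleophile enters at the far carbon and the charge develops next to oxygen, the small C8 methyl not overriding this. Chemoselectivity against ionisation at C2 and against aryne self-reaction (ene reaction at a prenyl group) rests on the weakly donating acetoxy group, the low-polarity medium and slow addition of 13 to an excess of 17.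

Step 9
Reactants: 19 (2S)-2-(4-acetoxyphenyl)-5,7-bis(methoxymethoxy)-8-methyl-6-(3-methylbut-2-en-1-yl)chroman-4-one
Product: 20 (2S)-5,7-dihydroxy-2-(4-hydroxyphenyl)-8-methyl-6-(3-methylbut-2-en-1-yl)chroman-4-one
Conditions: HCl (3 M), MeOH, 0 °C to rt
Reagents that add atoms: none
Why: acid-catalysed acetal exchange should remove both MOM ethers and acid-catalysed transesterification the aryl acetate, while no bond to C2 is touched and the cold acidic medium avoids the base-induced ring opening that would racemise a flavanone.

**Compound list**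

1 | 2,4,6-trihydroxybenzaldehyde | O=Cc1c(O)cc(O)cc1O | starting material
2 | 2-hydroxy-4,6-bis(methoxymethoxy)benzaldehyde | O=Cc1c(O)cc(OCOC)cc1OCOC | intermediate
3 | prenyl bromide (1-bromo-3-methylbut-2-ene) | CC(C)=CCBr | starting material
4 | 2,4-bis(methoxymethoxy)-6-[(3-methylbut-2-en-1-yl)oxy]benzaldehyde | O=Cc1c(OCC=C(C)C)cc(OCOC)cc1OCOC | intermediate
5 | 2,4-bis(methoxymethoxy)-5-(2-methylbut-3-en-2-yl)-6-oxocyclohexa-1,3-diene-1-carbaldehyde (racemic ortho-dienone) | O=CC1=C(OCOC)C=C(OCOC)C(C(C)(C)C=C)C1=O | intermediate
6 | 2,4-bis(methoxymethoxy)-3-(3-methylbut-2-en-1-yl)-6-oxocyclohexa-1,4-diene-1-carbaldehyde (racemic para-dienone) | O=CC1=C(OCOC)C(CC=C(C)C)C(OCOC)=CC1=O | intermediate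
7 | 6-hydroxy-2,4-bis(methoxymethoxy)-3-(3-methylbut-2-en-1-yl)benzaldehyde | O=Cc1c(O)cc(OCOC)c(CC=C(C)C)c1OCOC | intermediate
8 | ethyl 2-formyl-3,5-bis(methoxymethoxy)-4-(3-methylbut-2-en-1-yl)phenyl carbonate | CCOC(=O)Oc1cc(OCOC)c(CC=C(C)C)c(OCOC)c1C=O | intermediate
9 | 3,5-bis(methoxymethoxy)-2-methyl-4-(3-methylbut-2-en-1-yl)phenol | Cc1c(O)cc(OCOC)c(CC=C(C)C)c1OCOC | intermediate
10 | 2-bromo-3,5-bis(methoxymethoxy)-6-methyl-4-(3-methylbut-2-en-1-yl)phenol | Cc1c(O)c(Br)c(OCOC)c(CC=C(C)C)c1OCOC | intermediate
11 | [2-bromo-3,5-bis(methoxymethoxy)-6-methyl-4-(3-methylbut-2-en-1-yl)phenoxy]trimethylsilane | Cc1c(O[Si](C)(C)C)c(Br)c(OCOC)c(CC=C(C)C)c1OCOC | intermediate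
12 | lithium 3,5-bis(methoxymethoxy)-2-methyl-4-(3-methylbut-2-en-1-yl)-6-(trimethylsilyl)phenolate | Cc1c([O-])c([Si](C)(C)C)c(OCOC)c(CC=C(C)C)c1OCOC.[Li+] | intermediate
13 | 3,5-bis(methoxymethoxy)-2-methyl-4-(3-methylbut-2-en-1-yl)-6-(trimethylsilyl)phenyl trifluoromethanesulfonate | CC(C)=CCc1c(OCOC)c(C)c(OS(=O)(=O)C(F)(F)F)c([Si](C)(C)C)c1OCOC | intermediate
14 | 4-formylphenyl acetate (4-acetoxybenzaldehyde) | CC(=O)Oc1ccc(C=O)cc1 | starting material
15 | acetyl chloride | CC(=O)Cl | starting material
16 | ketene (ethenone) | C=C=O | intermediate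
17 | (S)-4-(4-acetoxyphenyl)oxetan-2-one | O=C1C[C@@H](c2ccc(OC(C)=O)cc2)O1 | intermediate
18 | 3,5-bis(methoxymethoxy)-6-methyl-4-(3-methylbut-2-en-1-yl)-1,2-didehydrobenzene (aryne across C8a–C4a) | CC(C)=CCC1=C(OCOC)C#CC(C)=C1OCOC | intermediate
19 | (2S)-2-(4-acetoxyphenyl)-5,7-bis(methoxymethoxy)-8-methyl-6-(3-methylbut-2-en-1-yl)chroman-4-one | CC(C)=CCc1c(OCOC)c(C)c2c(c1OCOC)C(=O)C[C@@H](c1ccc(OC(C)=O)cc1)O2 | intermediate
20 | (2S)-5,7-dihydroxy-2-(4-hydroxyphenyl)-8-methyl-6-(3-methylbut-2-en-1-yl)chroman-4-one | CC(C)=CCc1c(O)c(C)c2c(c1O)C(=O)C[C@@H](c1ccc(O)cc1)O2 | target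

**Step count and risks**

Total step count: 9. Longest linear sequence: 8 steps (steps 1–6, 8 and 9); the lactone is made in one step (step 7) and joins at step 8.

The three steps most likely to fail:

1. Step 8 (Proposed new method). The lactone oxygen may capture the aryne too slowly, so that the aryne is used up by ene reaction with a prenyl group of a second molecule or by oligomerisation. Capture through the carbonyl oxygen, loss of the acetate to fluoride, ionisation at the benzylic carbon or base-induced opening of the product ring would each erode the configuration at C2. The fallback uses known chemistry, sets out from 10 and returns at 20; it keeps the phenol oxygen of 10 as O1 and needs neither 13 nor 17. Double lithiation of 10 (n-BuLi, 2.2 equiv, THF, −78 °C: phenoxide formation, then bromine–lithium exchange) and acylation with N-methoxy-N-methylacetamide should give 1-[2-hydroxy-4,6-bis(methoxymethoxy)-3-methyl-5-(3-methylbut-2-en-1-yl)phenyl]ethan-1-one F1. Condensation with DMF dimethyl acetal (toluene, 90 °C) gives (E)-3-(dimethylamino)-1-[2-hydroxy-4,6-bis(methoxymethoxy)-3-methyl-5-(3-methylbut-2-en-1-yl)phenyl]prop-2-en-1-one F2, which should close in warm acetic acid to 5,7-bis(methoxymethoxy)-8-methyl-6-(3-methylbut-2-en-1-yl)-4H-chromen-4-one F3. Rhodium-catalysed asymmetric 1,4-addition of 4-(methoxymethoxy)phenylboronic acid with a chiral diene or bisphosphine ligand, the antipode being chosen for (2S), gives (2S)-5,7-bis(methoxymethoxy)-2-[4-(methoxymethoxy)phenyl]-8-methyl-6-(3-methylbut-2-en-1-yl)chroman-4-one F4, and acidic methanolysis as in step 9 gives 20.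

2. Step 7. Addition of the ammonium enolate to a non-activated aromatic aldehyde may be slow enough for ketene dimerisation to take over, facial selectivity may be insufficient, and the lactone may decarboxylate during purification. The fallback sets out from 14 and returns at 17, replacing the cycloaddition by aldol addition and lactonisation. A catalytic asymmetric Mukaiyama aldol addition of the trimethylsilyl ketene acetal of benzyl acetate to 14 (chiral titanium(IV) binaphthyl Schiff-base catalyst, antipode chosen for the (S)-carbinol) should give benzyl (3S)-3-(4-acetoxyphenyl)-3-[(trimethylsilyl)oxy]propanoate F5, desilylated on mildly acidic work-up to benzyl (3S)-3-(4-acetoxyphenyl)-3-hydroxypropanoate F6. Hydrogenolysis (H2, Pd/C, EtOAc) gives (3S)-3-(4-acetoxyphenyl)-3-hydroxypropanoic acid F7. Lactonisation by carboxyl activation (PhSO2Cl, pyridine, 0 °C) leaves the carbinol C–O bond intact and should give 17 with retention.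

3. Step 3. The ortho-dienone may enolise before the second shift, which leaves a reverse-prenyl group ortho to the hydroxyl, or the formyl group may be lost after ipso attack. The fallback sets out from 2 and returns at 9, placing the prenyl group by directed ortho-metalation instead of the sigmatropic relay. Compound 2 is reduced as in step 4 through ethyl 2-formyl-3,5-bis(methoxymethoxy)phenyl carbonate F8 (ClCO2Et, Et3N; then NaBH4) to 3,5-bis(methoxymethoxy)-2-methylphenol F9. Silylation (TIPSCl, imidazole, DMF) gives [3,5-bis(methoxymethoxy)-2-methylphenoxy]tri(propan-2-yl)silane F10. n-BuLi (THF, 0 °C) should remove the proton between the two MOM ethers; transmetalation to copper (CuI) and alkylation with 3 give [3,5-bis(methoxymethoxy)-2-methyl-4-(3-methylbut-2-en-1-yl)phenoxy]tri(propan-2-yl)silane F11, and TBAF (THF, 0 °C) gives 9.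

**Further compounds**

F1 | step 8 | 1-[2-hydroxy-4,6-bis(methoxymethoxy)-3-methyl-5-(3-methylbut-2-en-1-yl)phenyl]ethan-1-one | CC(=O)c1c(O)c(C)c(OCOC)c(CC=C(C)C)c1OCOC
F2 | step 8 | (E)-3-(dimethylamino)-1-[2-hydroxy-4,6-bis(methoxymethoxy)-3-methyl-5-(3-methylbut-2-en-1-yl)phenyl]prop-2-en-1-one | CN(C)/C=C/C(=O)c1c(O)c(C)c(OCOC)c(CC=C(C)C)c1OCOC
F3 | step 8 | 5,7-bis(methoxymethoxy)-8-methyl-6-(3-methylbut-2-en-1-yl)-4H-chromen-4-one | CC(C)=CCc1c(OCOC)c(C)c2occc(=O)c2c1OCOC
F4 | step 8 | (2S)-5,7-bis(methoxymethoxy)-2-[4-(methoxymethoxy)phenyl]-8-methyl-6-(3-methylbut-2-en-1-yl)chroman-4-one | CC(C)=CCc1c(OCOC)c(C)c2c(c1OCOC)C(=O)C[C@@H](c1ccc(OCOC)cc1)O2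
F5 | step 7 | benzyl (3S)-3-(4-acetoxyphenyl)-3-[(trimethylsilyl)oxy]propanoate | O=C(OCc1ccccc1)C[C@@H](c1ccc(OC(C)=O)cc1)O[Si](C)(C)C
F6 | step 7 | benzyl (3S)-3-(4-acetoxyphenyl)-3-hydroxypropanoate | O=C(OCc1ccccc1)C[C@@H](c1ccc(OC(C)=O)cc1)O
F7 | step 7 | (3S)-3-(4-acetoxyphenyl)-3-hydroxypropanoic acid | O=C(O)C[C@@H](c1ccc(OC(C)=O)cc1)O
F8 | step 3 | ethyl 2-formyl-3,5-bis(methoxymethoxy)phenyl carbonate | CCOC(=O)Oc1cc(OCOC)cc(OCOC)c1C=O
F9 | step 3 | 3,5-bis(methoxymethoxy)-2-methylphenol | Cc1c(O)cc(OCOC)cc1OCOC
F10 | step 3 | [3,5-bis(methoxymethoxy)-2-methylphenoxy]tri(propan-2-yl)silane | Cc1c(O[Si](C(C)C)(C(C)C)C(C)C)cc(OCOC)cc1OCOC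
F11 | step 3 | [3,5-bis(methoxymethoxy)-2-methyl-4-(3-methylbut-2-en-1-yl)phenoxy]tri(propan-2-yl)silane | Cc1c(O[Si](C(C)C)(C(C)C)C(C)C)cc(OCOC)c(CC=C(C)C)c1OCOC
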